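**Plan**

- Cuts: the C8' methyl is traced back to a C8' ketone. This 2-alkylcyclohexanone (ring C) is cut at C8'–C9' and C9'–C10', so C9' leaves ring C together with the tether and the ene half, giving gem-dibromide 22 and cyclopentanone 7. In 22 the C7=C8 alkene is traced back to a C8 ketone, cut the same way (C8–C9, C9–C10; C9 from CH2Br2) and at C9–C11 (allyl bromide), which gives 7 a second time.
- Forward: rings A and D are the cyclohexane of (S)-Hajos–Parrish ketone (six steps to 7). Ring B arises by ring enlargement/allylation of 7, the alkene by triflate/methyl coupling, and the allyl terminus is raised to CHBr2. Ring C arises by insertion of that carbon (C9') into a second molecule of 7, which joins the halves; last, C8'=O becomes CH–CH3.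
- Enabling feature: in ring C the tether carbon C9' lies between the quaternary C10' and C8', which carries only a methyl group and can therefore be a carbonyl carbon. Such a ketone is the product of inserting a carbenoid carbon into the C(=O)–C(quaternary) bond of a trans-hydrindanone, and the four central carbons C9–C11–C11'–C9' can act as the carbenoid carbon at either end in turn.
- Stereochemistry: C10/C10' come from the (S)-ketone (they migrate with retention); C3/C3' from hydride reduction (equatorial OH); C5/C5' from hydrogenation anti to the angular methyl; C9, C9' and C8' from equilibration next to a carbonyl, each to the equatorial position.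

Key step: step 13

Numbering: each decalin is numbered like a drimane (C3 oxygen, C4 gem-dimethyl, C5/C10 ring fusion with the angular methyl on C10, C8, C9). Rings A (C1–C5, C10) and B (C5–C10) are the ene half; primed atoms form rings D (C1'–C5', C10') and C (C5'–C10') of the saturated half; the tether is C11 (on C9) and C11' (on C9'). Hydrindanes keep these numbers and lack C9. β is the face of the angular methyl.

Remark: 1, 8 and 9 are taken as commercial; TBS = tert-butyldimethylsilyl. The route relies on the expected preference of the carbenoid shift for the quaternary ring carbon (steps 7 and 13).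

**Step 1**
Reactants: 1 (S)-Hajos–Parrish ketone
Product: 2 C8 dioxolane ketal of 1 (C3 enone free)
Conditions: 2-ethyl-2-methyl-1,3-dioxolane, ethylene glycol (cat.), TsOH (cat.), rt
Reagents that add atoms: 2-ethyl-2-methyl-1,3-dioxolane, CCC1(C)OCCO1
Why: Acid-catalysed transketalisation reacts only at the saturated cyclopentanone carbonyl, the conjugated C3 carbonyl being far less electrophilic (chemoselective ketal protection).

**Step 2**
Reactants: 2 C8 dioxolane ketal
Product: 3 4,4-dimethyl-3-oxo ketal with the alkene moved to C5=C6 (five-membered ring)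
Conditions: KOt-Bu, MeI, t-BuOH/THF, 0 °C to rt
Reagents that add atoms: iodomethane, CI
Why: The extended dienolate is methylated twice at C4 with migration of the double bond out of conjugation (deconjugative α,α-dialkylation of an enone), which installs the gem-dimethyl group.

**Step 3**
Reactants: 3 dimethyl ketone
Product: 4 3β-alcohol (equatorial OH, cis to the angular methyl)
Conditions: NaBH4, MeOH, 0 °C
Reagents that add atoms: none
Why: Hydride adds along the axial direction from the α-face, away from the axial 4β-methyl, so the alcohol is equatorial (3β), as is usual for 4,4-dimethyl-3-oxo terpenoids (borohydride reduction).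

**Step 4**
Reactants: 4 3β-alcohol
Product: 5 3β-TBS ether
Conditions: TBSOTf, 2,6-lutidine, CH2Cl2, 0 °C
Reagents that add atoms: tert-butyldimethylsilyl triflate, CC(C)(C)[Si](C)(C)OS(=O)(=O)C(F)(F)F
Why: A silyl triflate with a hindered base silylates the neopentyl-type secondary alcohol without opening the ketal (silyl ether protection, stable to the organolithium steps).

**Step 5**
Reactants: 5 silyl ether
Product: 6 trans-fused (5α-H) saturated ketal
Conditions: H2 (4 atm), 10% Pd/C, EtOAc, rt
Reagents that add atoms: none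
Why: Heterogeneous hydrogenation should deliver hydrogen to C5=C6 from the α-face, the β-face being covered by the angular methyl and the 4β-methyl, which sets C5 (H α) and the trans ring fusion.

**Step 6**
Reactants: 6 saturated ketal
Product: 7 hydrindanone (3β-TBSO-4,4,10β-trimethyl-5α-hydrindan-8-one; C=O next to C10)
Conditions: PPTS, acetone/H2O, reflux
Reagents that add atoms: water, O
Why: Mild acid hydrolysis frees the cyclopentanone while the hindered secondary silyl ether survives (ketal deprotection).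

**Step 7**
Reactants: 7 hydrindanone; 8 dibromomethane; 9 allyl bromide
Product: 15 9β-allyl-3β-TBSO-4,4,10β-trimethyl-5α-decal-8-one, via dibromomethyllithium 10 (not isolated), via dibromo alkoxide adduct 11 (not isolated), via β-oxido carbenoid 12 (not isolated), via lithium enolate 13 (not isolated), via allyl ketone C9 epimer mixture 14 (not isolated)
Conditions: 8, LiN(i-Pr)2, THF/Et2O, −95 °C; 7; n-BuLi, −95 to −20 °C; HMPA, 9, −40 to 0 °C; then NaOMe (cat.), MeOH, rt
Reagents that add atoms: none
Why: Dibromomethyllithium adds to the cyclopentanone, bromine–lithium exchange gives the β-oxido carbenoid, and its 1,2-shift of the quaternary C10 enlarges the ring to a regiodefined cyclohexanone enolate (β-oxido carbenoid ring enlargement); this enolate is C-allylated at C9, and methoxide equilibration places the allyl group equatorial (β).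

**Step 8**
Reactants: 15 allyl ketone
Product: 17 C7=C8 enol triflate, via kinetic lithium enolate 16 (not isolated)
Conditions: LiN(i-Pr)2, THF, −78 °C; PhNTf2, −78 °C to rt
Reagents that add atoms: N-phenylbis(trifluoromethanesulfonimide), O=S(=O)(N(c1ccccc1)S(=O)(=O)C(F)(F)F)C(F)(F)F
Why: Kinetic deprotonation takes the unhindered C7 methylene and not the tertiary C9–H beside the quaternary carbon, and O-triflation fixes the double bond at C7=C8 (enol triflate formation).

**Step 9**
Reactants: 17 enol triflate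
Product: 18 diene (9β-allyl-3β-TBSO-4,4,8,10β-tetramethyl-5α-octal-7-ene)
Conditions: MeMgBr, Fe(acac)3 (cat.), THF/NMP, −30 to 0 °C
Reagents that add atoms: methylmagnesium bromide, C[Mg]Br
Why: Iron-catalysed cross-coupling of an alkenyl triflate with a methyl Grignard reagent replaces OTf by methyl without moving the double bond and tolerates the terminal alkene and the silyl ether.

**Step 10**
Reactants: 18 diene
Product: 20 primary alcohol (9β-(3-hydroxypropyl)), via B-alkyl-9-borabicyclononane 19 (not isolated)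
Conditions: 9-BBN, THF, rt; then NaOH, H2O2, 0 °C to rt
Reagents that add atoms: hydrogen peroxide, OO
Why: 9-BBN hydroborates the monosubstituted alkene at its terminal carbon and leaves the hindered trisubstituted ring alkene untouched (anti-Markovnikov hydroboration–oxidation).

**Step 11**
Reactants: 20 primary alcohol
Product: 21 aldehyde (9β-(3-oxopropyl))
Conditions: Dess–Martin periodinane, NaHCO3, CH2Cl2, rt
Reagents that add atoms: none
Why: Dess–Martin oxidation stops at the aldehyde under buffered conditions that spare the alkene and the silyl ether.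

**Step 12**
Reactants: 21 aldehyde
Product: 22 gem-dibromide (9β-(3,3-dibromopropyl); CHBr2 carbon = C9')
Conditions: (PhO)3P, Br2, CH2Cl2, −78 °C; Et3N, 21, −78 °C to rt
Reagents that add atoms: bromine, BrBr
Why: The preformed dibromophosphorane activates the aldehyde oxygen and bromide replaces it twice with loss of triphenyl phosphate (deoxygenative gem-dihalogenation of an aldehyde), with no free bromine left to attack the alkene.

**Step 13**
Reactants: 22 gem-dibromide; 7 hydrindanone
Product: 27 bis-silyl ketone (ene half joined through C11–C11' to the equatorial β-position C9' of 3'β-TBSO-4',4',10'β-trimethyl-5'α-decal-8'-one), via lithiated dibromide 23 (not isolated), via dibromo alkoxide adduct 24 (not isolated), via β-oxido carbenoid 25 (not isolated), via lithium enolate 26 (not isolated)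
Conditions: 22, LiN(i-Pr)2, THF/Et2O, −105 °C; 7 (1.3 equiv); n-BuLi, −105 to 0 °C; MeOH, rt
Reagents that add atoms: none
Why: Deprotonation of 22 gives the α,α-dibromoalkyllithium 23, which adds to the cyclopentanone carbonyl C8' of 7 anti to the angular methyl; bromine–lithium exchange of alkoxide 24 gives the β-oxido carbenoid 25, in which the ring bond C8'–C10' shifts to the carbenoid carbon C9' with loss of LiBr and leaves lithium enolate 26. The closest known reaction type is the β-oxido carbenoid one-carbon ring enlargement of cycloalkanones with (1,1-dibromoalkyl)lithium reagents, used here as a fragment coupling that makes both C8'–C9' and the hindered C9'–C10' bond. Ring C is not closed by a cyclization: the cyclopentane C5'–C6'–C7'–C8'–C10' grows to the cyclohexane by insertion of C9' (a 1,2-alkyl shift), and the trans ring fusion is carried over because C10' migrates with retention. The only new stereocentre, C9', is set after the shift: protonation of 26 and equilibration by the lithium methoxide formed put the tether equatorial (β), since the axial position meets three syn-axial hydrogens (on C1', C5', C7'), so both faces of addition and both carbenoid epimers converge on one ketone. The selectivity needed is migration of C10' and not of the methylene C7'; the electron-poor carbenoid carbon is expected to accept the more substituted, better donating quaternary carbon, as in pinacol-type shifts, and step 7 tests this on the same ketone with the parent reagent.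

**Step 14**
Reactants: 27 bis-silyl ketone
Product: 28 methyl enol ether (C8'=CH–OMe, E/Z mixture)
Conditions: Ph3P(CH2OMe)Cl, KOt-Bu, THF, 0 °C to reflux
Reagents that add atoms: (methoxymethyl)triphenylphosphonium chloride, COC[P+](c1ccccc1)(c1ccccc1)c1ccccc1.[Cl-]
Why: Wittig olefination with the methoxymethylene ylide adds the carbon that becomes the C8' methyl (one-carbon homologation of a ketone); the alkene geometry is of no consequence.

**Step 15**
Reactants: 28 enol ether
Product: 30 dihydroxy aldehyde (8'α-formyl, equatorial), via aldehyde C8' epimer mixture 29 (not isolated)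
Conditions: aq. HF (48%), MeCN/THF, rt; then K2CO3, MeOH, rt
Reagents that add atoms: water, O
Why: Aqueous HF hydrolyses the enol ether and removes both silyl ethers, and carbonate then epimerises C8' to the equatorial formyl group, trans to the equatorial tether and free of the syn-axial clash with the angular methyl (thermodynamic control).

**Step 16**
Reactants: 30 dihydroxy aldehyde
Product: 32 target diol, via hydrazone 31 (not isolated)
Conditions: N2H4·H2O, KOH, diethylene glycol, 130 °C then 200 °C
Reagents that add atoms: none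
Why: Wolff–Kishner reduction (Huang–Minlon conditions) turns the formyl group into the methyl group through the hydrazone without touching the trisubstituted alkene or the secondary alcohols, and the equatorial configuration at C8' is kept.

**Compound list**

1 | (S)-Hajos–Parrish ketone, (7aS)-7a-methyl-2,3,7,7a-tetrahydro-1H-indene-1,5(6H)-dione | C[C@]12CCC(=O)C=C1CCC2=O | starting material
2 | C8 spiro-dioxolane ketal of 1 (enone free) | C[C@]12CCC(=O)C=C1CCC23OCCO3 | intermediate
3 | 4,4-dimethyl-3-oxo-5-ene ketal | C[C@]12CCC(=O)C(C)(C)C1=CCC23OCCO3 | intermediate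
4 | 3β-hydroxy-4,4-dimethyl-5-ene ketal | C[C@]12CC[C@H](O)C(C)(C)C1=CCC23OCCO3 | intermediate
5 | 3β-TBS ether of 4 | C[C@]12CC[C@H](O[Si](C)(C)C(C)(C)C)C(C)(C)C1=CCC23OCCO3 | intermediate
6 | 3β-TBSO-4,4,10β-trimethyl-5α-hydrindane C8 ketal (trans-fused) | C[C@]12CC[C@H](O[Si](C)(C)C(C)(C)C)C(C)(C)[C@@H]1CCC23OCCO3 | intermediate
7 | 3β-TBSO-4,4,10β-trimethyl-5α-hydrindan-8-one | C[C@]12CC[C@H](O[Si](C)(C)C(C)(C)C)C(C)(C)[C@@H]1CCC2=O | intermediate
8 | dibromomethane | BrCBr | starting material
9 | allyl bromide | C=CCBr | starting material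
10 | dibromomethyllithium | [Li]C(Br)Br | intermediate (not isolated)
11 | lithium alkoxide of the 8-(dibromomethyl)-8β-ol (α-face adduct) | BrC(Br)[C@]1(O[Li])CC[C@H]2C(C)(C)[C@@H](O[Si](C)(C)C(C)(C)C)CC[C@]12C | intermediate (not isolated)
12 | β-oxido carbenoid (C8 alkoxide, bromo(lithio)methyl group) | [Li]C(Br)[C@]1(O[Li])CC[C@H]2C(C)(C)[C@@H](O[Si](C)(C)C(C)(C)C)CC[C@]12C | intermediate (not isolated)
13 | lithium C8=C9 enolate of the ring-enlarged decalone | C1=C(O[Li])CC[C@H]2C(C)(C)[C@@H](O[Si](C)(C)C(C)(C)C)CC[C@]12C | intermediate (not isolated)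
14 | 9-allyl-decal-8-one, C9 epimer mixture | C=CCC1C(=O)CC[C@H]2C(C)(C)[C@@H](O[Si](C)(C)C(C)(C)C)CC[C@]12C | intermediate (not isolated)
15 | 9β-allyl-3β-TBSO-4,4,10β-trimethyl-5α-decal-8-one | C=CC[C@H]1C(=O)CC[C@H]2C(C)(C)[C@@H](O[Si](C)(C)C(C)(C)C)CC[C@]12C | intermediate
16 | kinetic lithium C7=C8 enolate of 15 | C=CC[C@H]1C(O[Li])=CC[C@H]2C(C)(C)[C@@H](O[Si](C)(C)C(C)(C)C)CC[C@]12C | intermediate (not isolated)
17 | C7=C8 enol triflate | C=CC[C@H]1C(OS(=O)(=O)C(F)(F)F)=CC[C@H]2C(C)(C)[C@@H](O[Si](C)(C)C(C)(C)C)CC[C@]12C | intermediate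
18 | 9β-allyl-3β-TBSO-4,4,8,10β-tetramethyl-5α-octal-7-ene | C=CC[C@H]1C(C)=CC[C@H]2C(C)(C)[C@@H](O[Si](C)(C)C(C)(C)C)CC[C@]12C | intermediate
19 | B-alkyl-9-borabicyclononane from 18 | C1CC2CCCC(C1)B2CCC[C@H]1C(C)=CC[C@H]2C(C)(C)[C@@H](O[Si](C)(C)C(C)(C)C)CC[C@]12C | intermediate (not isolated)
20 | 9β-(3-hydroxypropyl) ene-half alcohol | OCCC[C@H]1C(C)=CC[C@H]2C(C)(C)[C@@H](O[Si](C)(C)C(C)(C)C)CC[C@]12C | intermediate
21 | 9β-(3-oxopropyl) ene-half aldehyde | O=CCC[C@H]1C(C)=CC[C@H]2C(C)(C)[C@@H](O[Si](C)(C)C(C)(C)C)CC[C@]12C | intermediate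
22 | 9β-(3,3-dibromopropyl) ene-half gem-dibromide | BrC(Br)CC[C@H]1C(C)=CC[C@H]2C(C)(C)[C@@H](O[Si](C)(C)C(C)(C)C)CC[C@]12C | intermediate
23 | 1,1-dibromoalkyllithium from 22 | [Li]C(Br)(Br)CC[C@H]1C(C)=CC[C@H]2C(C)(C)[C@@H](O[Si](C)(C)C(C)(C)C)CC[C@]12C | intermediate (not isolated)
24 | dibromo lithium alkoxide adduct of 23 and 7 (α-face adduct) | CC1=CC[C@H]2C(C)(C)[C@@H](O[Si](C)(C)C(C)(C)C)CC[C@]2(C)[C@H]1CCC(Br)(Br)[C@]1(O[Li])CC[C@H]2C(C)(C)[C@@H](O[Si](C)(C)C(C)(C)C)CC[C@]12C | intermediate (not isolated)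
25 | β-oxido carbenoid (bromo(lithio) carbon C9') | CC1=CC[C@H]2C(C)(C)[C@@H](O[Si](C)(C)C(C)(C)C)CC[C@]2(C)[C@H]1CCC([Li])(Br)[C@]1(O[Li])CC[C@H]2C(C)(C)[C@@H](O[Si](C)(C)C(C)(C)C)CC[C@]12C | intermediate (not isolated)
26 | lithium C8'=C9' enolate of the ring-enlarged ketone | CC1=CC[C@H]2C(C)(C)[C@@H](O[Si](C)(C)C(C)(C)C)CC[C@]2(C)[C@H]1CCC1=C(O[Li])CC[C@H]2C(C)(C)[C@@H](O[Si](C)(C)C(C)(C)C)CC[C@]12C | intermediate (not isolated)
27 | bis-TBS 8'-ketone (tether β on C9') | CC1=CC[C@H]2C(C)(C)[C@@H](O[Si](C)(C)C(C)(C)C)CC[C@]2(C)[C@H]1CC[C@H]1C(=O)CC[C@H]2C(C)(C)[C@@H](O[Si](C)(C)C(C)(C)C)CC[C@]12C | intermediate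
28 | bis-TBS 8'-(methoxymethylene) enol ether, E/Z mixture | CC1=CC[C@H]2C(C)(C)[C@@H](O[Si](C)(C)C(C)(C)C)CC[C@]2(C)[C@H]1CC[C@H]1C(=COC)CC[C@H]2C(C)(C)[C@@H](O[Si](C)(C)C(C)(C)C)CC[C@]12C | intermediate
29 | 8'-formyl diol, C8' epimer mixture | CC1=CC[C@H]2C(C)(C)[C@@H](O)CC[C@]2(C)[C@H]1CC[C@H]1C(C=O)CC[C@H]2C(C)(C)[C@@H](O)CC[C@]12C | intermediate (not isolated)
30 | 8'α-formyl diol (formyl equatorial) | CC1=CC[C@H]2C(C)(C)[C@@H](O)CC[C@]2(C)[C@H]1CC[C@H]1[C@H](C=O)CC[C@H]2C(C)(C)[C@@H](O)CC[C@]12C | intermediate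
31 | hydrazone of 30 | CC1=CC[C@H]2C(C)(C)[C@@H](O)CC[C@]2(C)[C@H]1CC[C@H]1[C@H](C=NN)CC[C@H]2C(C)(C)[C@@H](O)CC[C@]12C | intermediate (not isolated)
32 | target diol (CNP0194061.1) | CC1=CC[C@H]2C(C)(C)[C@@H](O)CC[C@]2(C)[C@H]1CC[C@H]1[C@H](C)CC[C@H]2C(C)(C)[C@@H](O)CC[C@]12C | target

**Totals and risks**

Total step count: 16. Longest linear sequence: 16 (7 is made once and used in steps 7 and 13).

Steps most likely to fail:

1. Step 13. The tertiary dibromoalkyllithium may add too slowly to the neopentyl cyclopentanone and be lost by α-elimination or by enolising 7, or the methylene C7' may migrate in place of C10'. Fallback (cationic epoxy alcohol semipinacol with a small alkenyl nucleophile), from 22 and 7 back to 27: excess LiN(i-Pr)2 eliminates HBr twice from 22 to give the terminal alkyne F1. Hydrozirconation with Cp2Zr(H)Cl and iodination give the (E)-alkenyl iodide F2, and t-BuLi gives the alkenyllithium F3, which adds to 7 from the α-face to give the tertiary allylic alcohol F4. VO(acac)2/t-BuOOH epoxidises only the allylic alkene to the epoxy alcohol F5. BF3·OEt2 at −78 °C opens the epoxide at C9' with migration of C10' to the ring-enlarged β-hydroxy ketone F6. MsCl/Et3N gives the mesylate F7 and DBU the alkylidene ketone F8. Conjugate reduction with [(Ph3P)CuH]6 and methoxide equilibration return 27.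

2. Step 7. The wrong ring bond may migrate, or proton transfer between enolate 13 and alkylated ketone may lead to allylation at C7 and double allylation. Fallback from 7 back to 15: vinylmagnesium bromide with CeCl3 adds to 7 to give the tertiary allylic alcohol F9. VO(acac)2/t-BuOOH gives the epoxy alcohol F10, and BF3·OEt2 gives the ring-enlarged 9-(hydroxymethyl) ketone F11 by semipinacol shift. MsCl/Et3N gives the mesylate F12 and DBU the exocyclic enone F13. 1,4-Addition of (CH2=CH)2CuLi (from vinyllithium and CuI) followed by methoxide equilibration gives 15.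

3. Step 14. The basic ylide may enolise the hindered, α-branched ketone instead of adding to it. Fallback from 27 back to 30: reductive cyanation with TosMIC, KOt-Bu in DME/EtOH gives the nitrile F14 (C8' epimers). Reduction with i-Bu2AlH and hydrolysis give the silylated aldehyde F15. The conditions of step 15 (aq. HF, then K2CO3/MeOH) give 30.

**Further compounds**

F1 | step 13 | ene-half terminal alkyne (9β-propargyl) | C#CC[C@H]1C(C)=CC[C@H]2C(C)(C)[C@@H](O[Si](C)(C)C(C)(C)C)CC[C@]12C
F2 | step 13 | (E)-alkenyl iodide | I/C=C/C[C@H]1C(C)=CC[C@H]2C(C)(C)[C@@H](O[Si](C)(C)C(C)(C)C)CC[C@]12C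
F3 | step 13 | (E)-alkenyllithium | [Li]/C=C/C[C@H]1C(C)=CC[C@H]2C(C)(C)[C@@H](O[Si](C)(C)C(C)(C)C)CC[C@]12C
F4 | step 13 | tertiary allylic alcohol (8'β-OH, E-alkene) | CC1=CC[C@H]2C(C)(C)[C@@H](O[Si](C)(C)C(C)(C)C)CC[C@]2(C)[C@H]1C/C=C/[C@]1(O)CC[C@H]2C(C)(C)[C@@H](O[Si](C)(C)C(C)(C)C)CC[C@]12C
F5 | step 13 | epoxy alcohol (trans-epoxide, both diastereomers usable) | CC1=CC[C@H]2C(C)(C)[C@@H](O[Si](C)(C)C(C)(C)C)CC[C@]2(C)[C@H]1CC1OC1[C@]1(O)CC[C@H]2C(C)(C)[C@@H](O[Si](C)(C)C(C)(C)C)CC[C@]12C
F6 | step 13 | ring-enlarged β-hydroxy ketone (OH on C11', C9' and C11' unassigned) | CC1=CC[C@H]2C(C)(C)[C@@H](O[Si](C)(C)C(C)(C)C)CC[C@]2(C)[C@H]1CC(O)C1C(=O)CC[C@H]2C(C)(C)[C@@H](O[Si](C)(C)C(C)(C)C)CC[C@]12C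
F7 | step 13 | mesylate of F6 | CC1=CC[C@H]2C(C)(C)[C@@H](O[Si](C)(C)C(C)(C)C)CC[C@]2(C)[C@H]1CC(OS(C)(=O)=O)C1C(=O)CC[C@H]2C(C)(C)[C@@H](O[Si](C)(C)C(C)(C)C)CC[C@]12C
F8 | step 13 | alkylidene ketone (C9'=C11') | CC1=CC[C@H]2C(C)(C)[C@@H](O[Si](C)(C)C(C)(C)C)CC[C@]2(C)[C@H]1CC=C1C(=O)CC[C@H]2C(C)(C)[C@@H](O[Si](C)(C)C(C)(C)C)CC[C@]12C
F9 | step 7 | 8α-vinyl-8β-hydroxy hydrindane | C=C[C@]1(O)CC[C@H]2C(C)(C)[C@@H](O[Si](C)(C)C(C)(C)C)CC[C@]12C
F10 | step 7 | epoxy alcohol from F9 | C1OC1[C@]1(O)CC[C@H]2C(C)(C)[C@@H](O[Si](C)(C)C(C)(C)C)CC[C@]12C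
F11 | step 7 | 9-(hydroxymethyl)decal-8-one | OCC1C(=O)CC[C@H]2C(C)(C)[C@@H](O[Si](C)(C)C(C)(C)C)CC[C@]12C
F12 | step 7 | mesylate of F11 | CS(=O)(=O)OCC1C(=O)CC[C@H]2C(C)(C)[C@@H](O[Si](C)(C)C(C)(C)C)CC[C@]12C
F13 | step 7 | 9-methylenedecal-8-one | C=C1C(=O)CC[C@H]2C(C)(C)[C@@H](O[Si](C)(C)C(C)(C)C)CC[C@]12C
F14 | step 14 | bis-TBS 8'-nitrile (C8' epimers) | CC1=CC[C@H]2C(C)(C)[C@@H](O[Si](C)(C)C(C)(C)C)CC[C@]2(C)[C@H]1CC[C@H]1C(C#N)CC[C@H]2C(C)(C)[C@@H](O[Si](C)(C)C(C)(C)C)CC[C@]12C
F15 | step 14 | bis-TBS 8'-aldehyde (C8' epimers) | CC1=CC[C@H]2C(C)(C)[C@@H](O[Si](C)(C)C(C)(C)C)CC[C@]2(C)[C@H]1CC[C@H]1C(C=O)CC[C@H]2C(C)(C)[C@@H](O[Si](C)(C)C(C)(C)C)CC[C@]12C
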